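The cis-lactone is disconnected at C8–O and then at C7–C11/C8–C11, so that its two carbons C11 and C12 come from a diazoacetate and the ring from an anisole. In one operation the key step adds the carbene from tert-butyl diazoacetate (CuOTf, chiral bis(oxazoline)) across C7=C8, forming C7–C11 and C8–C11, the cyclopropane ring and the C7 configuration. It exploits the electron-rich trisubstituted enol-ether bond C7=C8 of the six-membered ring C5–C10, which lies beside an inert tetrasubstituted C5=C10 bond. The precursor is the Birch-derived 1-methoxycyclohexa-1,4-diene carrying the C14 methyl on C10 and the (S)-configured C1–C4 chain on C5 as a triisopropylsilyl ether.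

Key step: step 6

Numbering used throughout: ring carbons C5–C10 (C5 bears the chain C4–C1 with the C15 methyl on C4, C10 bears the C14 methyl); lactone C7–C11–C12(=O)–O–C8; exocyclic methylene C13.

Remark on the chemistry: O1 is carried as a triisopropylsilyl ether because a primary tert-butyldimethylsilyl ether would be at risk in the aqueous acid that opens the cyclopropane; the carbon skeletons of the diene and of the cyclopropane are not affected by this choice.

Step 1
Reactants: 1 4-methoxy-2-methylbenzaldehyde
Product: 2 1-ethenyl-4-methoxy-2-methylbenzene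
Conditions: Ph3PCH3Br, KOt-Bu, THF, 0 °C to rt
Reagents that add atoms: methyltriphenylphosphonium bromide, C[P+](c1ccccc1)(c1ccccc1)c1ccccc1.[Br-]
Why: Wittig methylenation of an aryl aldehyde with the non-stabilised ylide is reliable, the ortho-methyl group is too small to hinder it, and no stereocentre is formed.

Step 2
Reactants: 2 1-ethenyl-4-methoxy-2-methylbenzene; 3 ethylene
Product: 4 1-[(2S)-but-3-en-2-yl]-4-methoxy-2-methylbenzene
Conditions: [Ni(C3H5)Br]2 (1 mol %), binaphthol-derived phosphoramidite with an N,N-bis(1-phenylethyl)amino group (2 mol %, antipode that gives the (S)-alkene), Na[B(3,5-(CF3)2C6H3)4] (2 mol %), ethylene (1 atm), CH2Cl2, −70 °C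
Reagents that add atoms: ethylene (compound 3), C=C
Why: Nickel-catalysed asymmetric hydrovinylation, in which the cationic nickel hydride adds to the styrene to give an η3-benzylic species, ethylene inserts at the benzylic carbon and β-hydride elimination releases the branched 3-arylbut-1-ene; the chiral phosphoramidite selects the enantioface and so sets C4 as (S), and electron-rich and ortho-substituted styrenes are established substrates.

Step 3
Reactants: 4 1-[(2S)-but-3-en-2-yl]-4-methoxy-2-methylbenzene
Product: 6 (4S)-4-(4-methoxy-2-methylphenyl)pentan-1-ol, via aldehyde 5 (not isolated)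
Conditions: Rh(acac)(CO)2 (1 mol %), Xantphos (2 mol %), CO/H2 (1:1, 10 bar), toluene, 70 °C; vent; then NaBH4, MeOH, 0 °C
Reagents that add atoms: carbon monoxide, [C-]#[O+]
Why: Rhodium-catalysed linear hydroformylation with a wide-bite-angle diphosphine puts the formyl group on the terminal carbon (the allylic branch reinforces the anti-Markovnikov preference and C4 is not touched), and NaBH4 reduces the aldehyde to the primary alcohol in the same pot.

Step 4
Reactants: 6 (4S)-4-(4-methoxy-2-methylphenyl)pentan-1-ol
Product: 7 {[(4S)-4-(4-methoxy-2-methylphenyl)pentyl]oxy}tri(propan-2-yl)silane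
Conditions: i-Pr3SiCl, imidazole, DMF, rt
Reagents that add atoms: chlorotriisopropylsilane, CC(C)[Si](Cl)(C(C)C)C(C)C
Why: Standard silylation of a primary alcohol, giving an ether that tolerates lithium in ammonia, carbene transfer, dilute aqueous acid and the later oxidation and enolate steps.

Step 5
Reactants: 7 {[(4S)-4-(4-methoxy-2-methylphenyl)pentyl]oxy}tri(propan-2-yl)silane
Product: 8 {[(4S)-4-(4-methoxy-2-methylcyclohexa-1,4-dien-1-yl)pentyl]oxy}tri(propan-2-yl)silane
Conditions: Li, NH3 (l), t-BuOH, THF, −78 to −33 °C; MeOH quench; product kept over K2CO3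
Reagents that add atoms: none
Why: Birch reduction of an anisole protonates the ring ortho and meta to the methoxy group so that the surviving double bonds carry the donor substituents, which gives the 1,4-diene with C7=C8 as enol ether and C5=C10 tetrasubstituted; the alcohol proton source prevents amide-induced conjugation and C4 is not involved.

Step 6
Reactants: 8 {[(4S)-4-(4-methoxy-2-methylcyclohexa-1,4-dien-1-yl)pentyl]oxy}tri(propan-2-yl)silane; 9 tert-butyl diazoacetate
Product: 10 tert-butyl (1S,6R,7R)-1-methoxy-3-methyl-4-[(2S)-5-(triisopropylsilyloxy)pentan-2-yl]bicyclo[4.1.0]hept-3-ene-7-carboxylate (exo ester; C8 = C1, C7 = C6, C11 = C7 of the bicycle)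
Conditions: (CuOTf)2·C6H6 (1 mol %), 2,2′-(propane-2,2-diyl)bis[(4S)-4-tert-butyl-4,5-dihydro-1,3-oxazole] (2.2 mol %), CH2Cl2, 0 °C to rt, 9 (2 equiv) added over 10 h by syringe pump; chromatography on Et3N-deactivated silica to remove the endo ester
Reagents that add atoms: tert-butyl diazoacetate (compound 9), [N-]=[N+]=CC(=O)OC(C)(C)C
Why: The monovalent copper complex formed from CuOTf and the bis(oxazoline) L decomposes 9 with loss of N2 to the electrophilic carbene complex LCu=CHCO2t-Bu, which adds to the enol ether in a concerted but asynchronous [2+1] cycloaddition: C11 bonds first to the nucleophilic C7, positive charge builds at the methoxy-bearing C8, and C8–C11 closes as copper leaves. The closest known reaction type is the CuOTf–bis(oxazoline)-catalysed cyclopropanation of enol ethers and silyl enol ethers with diazoacetates, and achiral copper catalysts are known to cyclopropanate 1-methoxycyclohexa-1,4-dienes at the enol-ether bond. The three-membered ring C7–C8–C11 is closed by this suprafacial [2+1] addition across C7=C8, which makes the ring fusion necessarily cis. C7 is fixed by the enantioface of the enol ether that the ligand admits (C4 is too remote to bias it), C8 follows from C7 through the cis fusion, and C11 is set exo because the tert-butyl ester avoids the six-membered ring on the carbene face left open by the tert-butyl groups of the ligand. By analogy with terminal alkenes the (S,S)-ligand is expected to give (R)-C11 and hence the required (R)-C7 in the exo series, and its antipode is used should the sense prove opposite. The step needs chemoselectivity for C7=C8 over C5=C10 and over allylic C–H insertion, which the electron-rich trisubstituted enol ether, the hindered tetrasubstituted alkene and the slow addition of 9 secure, and it needs a high exo:endo ratio, because an endo ester formed on the same carbene face carries the opposite C7 configuration and is therefore removed before the ring is opened.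

Step 7
Reactants: 10 tert-butyl (1S,6R,7R)-1-methoxy-3-methyl-4-[(2S)-5-(triisopropylsilyloxy)pentan-2-yl]bicyclo[4.1.0]hept-3-ene-7-carboxylate
Product: 11 tert-butyl 2-{(1R)-4-methyl-6-oxo-3-[(2S)-5-(triisopropylsilyloxy)pentan-2-yl]cyclohex-3-en-1-yl}acetate
Conditions: 2 M aq. HCl, THF, 0 °C to rt, stopped at full conversion; NaHCO3 work-up; used at once
Reagents that add atoms: water, O
Why: Acid-promoted ring opening of a donor–acceptor (alkoxycyclopropane ester) cyclopropane, in which protonation on the ester side cleaves the push–pull C8–C11 bond and the oxocarbenium ion at C8 is hydrated and loses methanol to unveil the C8 ketone; C7 is not involved and keeps its configuration, and cold dilute acid with immediate use keeps C5=C10 out of conjugation.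

Step 8
Reactants: 11 tert-butyl 2-{(1R)-4-methyl-6-oxo-3-[(2S)-5-(triisopropylsilyloxy)pentan-2-yl]cyclohex-3-en-1-yl}acetate
Product: 13 (3aR,7aR)-6-methyl-5-[(2S)-5-(triisopropylsilyloxy)pentan-2-yl]-3a,4,7,7a-tetrahydro-1-benzofuran-2(3H)-one, via hydroxy ester 12 (not isolated)
Conditions: K[HB(s-Bu)3] (K-Selectride), THF, −78 °C; AcOH quench; then p-TsOH·H2O (cat.), toluene, 50 °C
Reagents that add atoms: none
Why: The bulky hydride attacks the C8 ketone from the less hindered equatorial direction, as with 2-alkylcyclohexanones, to give the alcohol cis to the C7 acetate arm ((R)-C8), and acid catalysis then closes the cis-fused γ-lactone by intramolecular transesterification with loss of tert-butanol.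

Step 9
Reactants: 13 (3aR,7aR)-6-methyl-5-[(2S)-5-(triisopropylsilyloxy)pentan-2-yl]-3a,4,7,7a-tetrahydro-1-benzofuran-2(3H)-one
Product: 14 (3aR,7aR)-6-methyl-5-[(2S)-5-(triisopropylsilyloxy)pentan-2-yl]-3a,7a-dihydro-1-benzofuran-2,4(3H,7H)-dione
Conditions: CrO3, 3,5-dimethylpyrazole, CH2Cl2, −20 °C
Reagents that add atoms: chromium trioxide, O=[Cr](=O)=O
Why: Allylic oxidation by the hexavalent chromium–3,5-dimethylpyrazole complex turns a ring allylic methylene into the enone; C6 is preferred because C9 is deactivated by the adjacent C8 acyloxy group (the effect that directs 3-acyloxy-5-ene steroids to their remote allylic position), the C14 methyl is a poorer hydrogen donor and the C4–H bond is held in the alkene plane by allylic strain, while the neutral medium spares the base-sensitive β-acyloxy ketone.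

Step 10
Reactants: 14 (3aR,7aR)-6-methyl-5-[(2S)-5-(triisopropylsilyloxy)pentan-2-yl]-3a,7a-dihydro-1-benzofuran-2,4(3H,7H)-dione
Product: 15 (3aS,4R,7aR)-4-hydroxy-6-methyl-5-[(2S)-5-(triisopropylsilyloxy)pentan-2-yl]-3a,4,7,7a-tetrahydro-1-benzofuran-2(3H)-one
Conditions: NaBH4, CeCl3·7H2O, MeOH, −78 °C
Reagents that add atoms: none
Why: Luche reduction gives 1,2-reduction of the enone, and hydride attacks C6 from the convex face of the cis-fused bicycle, anti to the C7–C11 bond, so that the new hydroxyl is cis to the lactone ((R)-C6); the low temperature avoids β-elimination of the lactone carboxylate.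

Step 11
Reactants: 15 (3aS,4R,7aR)-4-hydroxy-6-methyl-5-[(2S)-5-(triisopropylsilyloxy)pentan-2-yl]-3a,4,7,7a-tetrahydro-1-benzofuran-2(3H)-one
Product: 16 (3aR,4R,7aR)-4-[tert-butyl(dimethyl)silyl]oxy-6-methyl-5-[(2S)-5-(triisopropylsilyloxy)pentan-2-yl]-3a,4,7,7a-tetrahydro-1-benzofuran-2(3H)-one
Conditions: t-BuMe2SiOTf, 2,6-lutidine, CH2Cl2, −78 to 0 °C
Reagents that add atoms: tert-butyldimethylsilyl trifluoromethanesulfonate, CC(C)(C)[Si](C)(C)OS(=O)(=O)C(F)(F)F
Why: Silylation of the secondary allylic alcohol with a silyl triflate and a hindered base, which prevents proton quenching of the enolate and translactonisation of a C6 alkoxide onto C12 in the next step.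

Step 12
Reactants: 16 (3aR,4R,7aR)-4-[tert-butyl(dimethyl)silyl]oxy-6-methyl-5-[(2S)-5-(triisopropylsilyloxy)pentan-2-yl]-3a,4,7,7a-tetrahydro-1-benzofuran-2(3H)-one
Product: 19 (3aR,4R,7aR)-4-[tert-butyl(dimethyl)silyl]oxy-6-methyl-3-methylidene-5-[(2S)-5-(triisopropylsilyloxy)pentan-2-yl]-3a,4,7,7a-tetrahydro-1-benzofuran-2(3H)-one, via Mannich base 17 (not isolated), via ammonium iodide 18 (not isolated)
Conditions: LiN(i-Pr)2, THF, −78 °C; Me2N=CH2+ I−, −78 °C to rt; then MeI, MeOH, rt; then aq. NaHCO3, CH2Cl2, rt
Reagents that add atoms: N,N-dimethylmethyleneiminium iodide, C=[N+](C)C.[I-]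
Why: α-Methylenation of a γ-lactone by the Mannich reaction of its lithium enolate with the iminium salt, N-methylation and Hofmann-type elimination; C11 is the only acidic site, no leaving group sits on the β-carbon C7, and the C11 stereocentre of the Mannich base vanishes on elimination.

Step 13
Reactants: 19 (3aR,4R,7aR)-4-[tert-butyl(dimethyl)silyl]oxy-6-methyl-3-methylidene-5-[(2S)-5-(triisopropylsilyloxy)pentan-2-yl]-3a,4,7,7a-tetrahydro-1-benzofuran-2(3H)-one
Product: 20 britannilactone, (3aS,4R,7aR)-4-hydroxy-5-[(2S)-5-hydroxypentan-2-yl]-6-methyl-3-methylidene-3a,4,7,7a-tetrahydro-1-benzofuran-2(3H)-one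
Conditions: HF·pyridine, pyridine, THF, 0 °C to rt
Reagents that add atoms: none
Why: Fluoride cleavage of both silyl ethers under buffered conditions, which spare the α-methylene lactone from conjugate addition and the allylic C6 alcohol from ionisation.

Step 14
Reactants: 20 britannilactone
Product: 21 1,6-O,O-diacetylbritannilactone
Conditions: Ac2O, pyridine, DMAP (cat.), CH2Cl2, 0 °C to rt
Reagents that add atoms: acetic anhydride, CC(=O)OC(C)=O
Why: DMAP-catalysed acetylation of the primary C1 and the secondary allylic C6 hydroxyl groups, with no stereocentre touched.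

Compound list
1 | 4-methoxy-2-methylbenzaldehyde | COc1ccc(C=O)c(C)c1 | starting material
2 | 1-ethenyl-4-methoxy-2-methylbenzene | COc1ccc(C=C)c(C)c1 | intermediate
3 | ethylene | C=C | starting material
4 | 1-[(2S)-but-3-en-2-yl]-4-methoxy-2-methylbenzene | COc1ccc([C@@H](C)C=C)c(C)c1 | intermediate
5 | (4S)-4-(4-methoxy-2-methylphenyl)pentanal | COc1ccc([C@@H](C)CCC=O)c(C)c1 | intermediate (not isolated)
6 | (4S)-4-(4-methoxy-2-methylphenyl)pentan-1-ol | COc1ccc([C@@H](C)CCCO)c(C)c1 | intermediate
7 | {[(4S)-4-(4-methoxy-2-methylphenyl)pentyl]oxy}tri(propan-2-yl)silane | COc1ccc([C@@H](C)CCCO[Si](C(C)C)(C(C)C)C(C)C)c(C)c1 | intermediate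
8 | {[(4S)-4-(4-methoxy-2-methylcyclohexa-1,4-dien-1-yl)pentyl]oxy}tri(propan-2-yl)silane | COC1=CCC([C@@H](C)CCCO[Si](C(C)C)(C(C)C)C(C)C)=C(C)C1 | intermediate
9 | tert-butyl diazoacetate | [N-]=[N+]=CC(=O)OC(C)(C)C | starting material
10 | tert-butyl (1S,6R,7R)-1-methoxy-3-methyl-4-[(2S)-5-(triisopropylsilyloxy)pentan-2-yl]bicyclo[4.1.0]hept-3-ene-7-carboxylate (cis-fused, exo ester) | CO[C@@]12CC(C)=C([C@@H](C)CCCO[Si](C(C)C)(C(C)C)C(C)C)C[C@@H]1[C@H]2C(=O)OC(C)(C)C | intermediate
11 | tert-butyl 2-{(1R)-4-methyl-6-oxo-3-[(2S)-5-(triisopropylsilyloxy)pentan-2-yl]cyclohex-3-en-1-yl}acetate | O=C1CC(C)=C([C@@H](C)CCCO[Si](C(C)C)(C(C)C)C(C)C)C[C@@H]1CC(=O)OC(C)(C)C | intermediate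
12 | tert-butyl 2-{(1R,6R)-6-hydroxy-4-methyl-3-[(2S)-5-(triisopropylsilyloxy)pentan-2-yl]cyclohex-3-en-1-yl}acetate (cis) | O[C@@H]1CC(C)=C([C@@H](C)CCCO[Si](C(C)C)(C(C)C)C(C)C)C[C@@H]1CC(=O)OC(C)(C)C | intermediate (not isolated)
13 | (3aR,7aR)-6-methyl-5-[(2S)-5-(triisopropylsilyloxy)pentan-2-yl]-3a,4,7,7a-tetrahydro-1-benzofuran-2(3H)-one (cis-fused lactone) | C1C(=O)O[C@@H]2CC(C)=C([C@@H](C)CCCO[Si](C(C)C)(C(C)C)C(C)C)C[C@H]12 | intermediate
14 | (3aR,7aR)-6-methyl-5-[(2S)-5-(triisopropylsilyloxy)pentan-2-yl]-3a,7a-dihydro-1-benzofuran-2,4(3H,7H)-dione (C6 enone) | C1C(=O)O[C@@H]2CC(C)=C([C@@H](C)CCCO[Si](C(C)C)(C(C)C)C(C)C)C(=O)[C@H]12 | intermediate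
15 | (3aS,4R,7aR)-4-hydroxy-6-methyl-5-[(2S)-5-(triisopropylsilyloxy)pentan-2-yl]-3a,4,7,7a-tetrahydro-1-benzofuran-2(3H)-one (H6, H7, H8 all cis) | C1C(=O)O[C@@H]2CC(C)=C([C@@H](C)CCCO[Si](C(C)C)(C(C)C)C(C)C)[C@H](O)[C@H]12 | intermediate
16 | (3aR,4R,7aR)-4-[tert-butyl(dimethyl)silyl]oxy-6-methyl-5-[(2S)-5-(triisopropylsilyloxy)pentan-2-yl]-3a,4,7,7a-tetrahydro-1-benzofuran-2(3H)-one | C1C(=O)O[C@@H]2CC(C)=C([C@@H](C)CCCO[Si](C(C)C)(C(C)C)C(C)C)[C@H](O[Si](C)(C)C(C)(C)C)[C@H]12 | intermediate
17 | 3-[(dimethylamino)methyl] derivative of 16 (Mannich base, mixture of C11 epimers) | CN(C)CC1C(=O)O[C@@H]2CC(C)=C([C@@H](C)CCCO[Si](C(C)C)(C(C)C)C(C)C)[C@H](O[Si](C)(C)C(C)(C)C)[C@H]12 | intermediate (not isolated)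
18 | trimethylammonium iodide of 17 | C[N+](C)(C)CC1C(=O)O[C@@H]2CC(C)=C([C@@H](C)CCCO[Si](C(C)C)(C(C)C)C(C)C)[C@H](O[Si](C)(C)C(C)(C)C)[C@H]12.[I-] | intermediate (not isolated)
19 | (3aR,4R,7aR)-4-[tert-butyl(dimethyl)silyl]oxy-6-methyl-3-methylidene-5-[(2S)-5-(triisopropylsilyloxy)pentan-2-yl]-3a,4,7,7a-tetrahydro-1-benzofuran-2(3H)-one | C=C1C(=O)O[C@@H]2CC(C)=C([C@@H](C)CCCO[Si](C(C)C)(C(C)C)C(C)C)[C@H](O[Si](C)(C)C(C)(C)C)[C@H]12 | intermediate
20 | britannilactone, (3aS,4R,7aR)-4-hydroxy-5-[(2S)-5-hydroxypentan-2-yl]-6-methyl-3-methylidene-3a,4,7,7a-tetrahydro-1-benzofuran-2(3H)-one | C=C1C(=O)O[C@@H]2CC(C)=C([C@@H](C)CCCO)[C@H](O)[C@H]12 | intermediate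
21 | 1,6-O,O-diacetylbritannilactone, (4S)-4-[(3aR,4R,7aR)-4-acetyloxy-6-methyl-3-methylidene-2-oxo-2,3,3a,4,7,7a-hexahydro-1-benzofuran-5-yl]pentyl acetate | C=C1C(=O)O[C@@H]2CC(C)=C([C@@H](C)CCCOC(C)=O)[C@H](OC(C)=O)[C@H]12 | target

Total step count: 14
Longest linear sequence: 14 steps (1 to 21)

Steps most likely to fail

Step 6. The CuOTf–bis(oxazoline) catalyst may discriminate the enantiofaces of a trisubstituted cyclic enol ether poorly, and endo ester carrying the opposite C7 configuration may erode the purity further. Because C4 is already set, such errors appear as diastereomers, not as the enantiomer. The fallback hands control to a covalently bound auxiliary that also makes the stereoisomers separable. It sets out from 8. Menthol (the enantiomer that furnishes (R)-C7) is acylated with bromoacetyl bromide and pyridine to menthyl bromoacetate F1, which N,N′-ditosylhydrazine and DBU convert into menthyl diazoacetate F2. Diene 8 and F2 are combined under the same CuOTf–bis(oxazoline) conditions, both ligand antipodes being tried to find the matched pair, to give the menthyl ester analogue of 10, menthyl (1S,6R,7R)-cyclopropanecarboxylate F3. Its diastereomers differ next to the auxiliary and should be separable by chromatography or crystallisation. The pure isomer is opened with cold dilute HCl to menthyl keto ester F4, and K[HB(s-Bu)3] reduction followed by p-TsOH gives, through menthyl hydroxy ester F5, the lactone with release of menthol; the route is rejoined at 13.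

Step 9. Oxidation may leak to C9, to the C14 methyl or to C4–H, or the β-acyloxy enone may lose the lactone carboxylate by elimination. The fallback replaces hydrogen abstraction by a closed-shell ene and [2,3]-sigmatropic sequence with a different regiochemical bias. It sets out from 13. SeO2 with t-BuOOH in CH2Cl2 should bond selenium to the less hindered alkene carbon C10 and remove hydrogen from the methylene on C5, that is from C6, delivering the C6 allylic alcohol F6 as a mixture of C6 epimers (the (R)-epimer is 15 itself). Dess–Martin oxidation buffered with NaHCO3 then converges both epimers on the enone; the route is rejoined at 14.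

Step 7. Acid strong enough to open the ring may also move C5=C10 into conjugation with the new ketone, epimerise C7 or loosen the silyl ether. The fallback separates ring cleavage from release of the carbonyl group. It sets out from 10. Camphorsulfonic acid (cat.) in dry MeOH with HC(OMe)3 opens the cyclopropane and traps the oxocarbenium ion as the dimethyl ketal F7, in which no enolisable carbonyl exists and the tetrasubstituted alkene position is also the thermodynamically preferred one. The ketal is then hydrolysed with oxalic acid on wet silica gel in CH2Cl2, conditions as mild as those used for Birch enol ethers; the route is rejoined at 11.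

Further compounds
F1 | step 6 | menthyl bromoacetate (one enantiomer; menthyl group drawn without its configuration in F1–F5) | BrCC(=O)OC1CC(C)CCC1C(C)C
F2 | step 6 | menthyl diazoacetate | [N-]=[N+]=CC(=O)OC1CC(C)CCC1C(C)C
F3 | step 6 | menthyl (1S,6R,7R)-1-methoxy-3-methyl-4-[(2S)-5-(triisopropylsilyloxy)pentan-2-yl]bicyclo[4.1.0]hept-3-ene-7-carboxylate | CO[C@@]12CC(C)=C([C@@H](C)CCCO[Si](C(C)C)(C(C)C)C(C)C)C[C@@H]1[C@H]2C(=O)OC3CC(C)CCC3C(C)C
F4 | step 6 | menthyl 2-{(1R)-4-methyl-6-oxo-3-[(2S)-5-(triisopropylsilyloxy)pentan-2-yl]cyclohex-3-en-1-yl}acetate | O=C1CC(C)=C([C@@H](C)CCCO[Si](C(C)C)(C(C)C)C(C)C)C[C@@H]1CC(=O)OC2CC(C)CCC2C(C)C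
F5 | step 6 | menthyl 2-{(1R,6R)-6-hydroxy-4-methyl-3-[(2S)-5-(triisopropylsilyloxy)pentan-2-yl]cyclohex-3-en-1-yl}acetate | O[C@@H]1CC(C)=C([C@@H](C)CCCO[Si](C(C)C)(C(C)C)C(C)C)C[C@@H]1CC(=O)OC2CC(C)CCC2C(C)C
F6 | step 9 | (3aS,7aR)-4-hydroxy-6-methyl-5-[(2S)-5-(triisopropylsilyloxy)pentan-2-yl]-3a,4,7,7a-tetrahydro-1-benzofuran-2(3H)-one, mixture of C6 epimers | C1C(=O)O[C@@H]2CC(C)=C([C@@H](C)CCCO[Si](C(C)C)(C(C)C)C(C)C)C(O)[C@H]12
F7 | step 7 | tert-butyl 2-{(1R)-6,6-dimethoxy-4-methyl-3-[(2S)-5-(triisopropylsilyloxy)pentan-2-yl]cyclohex-3-en-1-yl}acetate | COC1(OC)CC(C)=C([C@@H](C)CCCO[Si](C(C)C)(C(C)C)C(C)C)C[C@@H]1CC(=O)OC(C)(C)C
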